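**Plan** (labdane numbering: ring A = C1–C5 + C10; ring B = C5–C10; C17 = ester carbon on C8; C11–C16 = side chain on C9; C20 = methyl on C10)
- Retrosynthesis, first cut: C12–C13 (sp3–sp2 Negishi coupling with a (Z)-β-iodoenoate).
- Second cut: C5–C10 together with C8–C9. Ring B is a cyclohexene whose C6=C7 bond is flanked by C5, C10, C9 and C8 (all four stereocentres), a complete Diels–Alder retron; ring A supplies, as C1–C4, the four-carbon tether of a 1,3,9-decatriene.
- The acyclic (2Z,4E,10E)-trienoate is cut at C1–C10, C3–C4, C5=C6 and C6–C7 around (S)-epichlorohydrin (C1–C3).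
- Forward: linear chain assembly, then one thermal intramolecular Diels–Alder reaction closes rings A and B together; the side chain is joined last.
- Stereochemistry: relative configuration from alkene geometry (E-C9=C10 gives C20/C11 cis; Z-C7=C8 gives the ester trans to C11; exo-tether chair gives the trans fusion). Absolute configuration from a temporary C2 silyloxy group (from (S)-epichlorohydrin) that must lie equatorial between the syn-axial C4 and C10 methyls; it is removed afterwards by Barton–McCombie deoxygenation.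

Key step: step 9

Remark: (S)-epichlorohydrin, methyl (Z)-3-iodoacrylate, methyl 4-hydroxybut-2-ynoate and Cl2CHBpin are taken as purchasable. TBS = tert-butyldimethylsilyl, PMB = 4-methoxybenzyl, Bpin = pinacolatoboryl.

**Step 1**
Reactants: 1 pent-3-yn-1-ol
Product: 2 1-methoxy-4-[(pent-3-yn-1-yloxy)methyl]benzene
Conditions: NaH, PMBCl, Bu4NI (cat.), THF/DMF, 0 → 23 °C
Reagents that add atoms: 4-methoxybenzyl chloride, COc1ccc(CCl)cc1
Why: Williamson etherification of the primary alkoxide; the PMB ether should survive the organometallic, hydride and thermal steps ahead and is removed oxidatively later without touching esters.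

**Step 2**
Reactants: 2 PMB ether of pent-3-yn-1-ol
Product: 4 1-({[(3E)-4-iodopent-3-en-1-yl]oxy}methyl)-4-methoxybenzene, via alkenylzirconocene chloride 3 (not isolated)
Conditions: Cp2Zr(H)Cl (2.2 equiv), THF, 50 °C; then I2, 0 °C
Reagents that add atoms: iodine, II
Why: syn-hydrozirconation under equilibrating conditions (excess hydride) should place zirconium on the less hindered, methyl-bearing alkyne carbon, and iodinolysis with retention gives the (E)-2-iodoalkene that fixes the later C9=C10 geometry (C20 cis to C11).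

**Step 3**
Reactants: 4 (E)-alkenyl iodide; 5 (S)-epichlorohydrin
Product: 8 (2S,4E)-1-chloro-7-(4-methoxybenzyloxy)-4-methylhept-4-en-2-ol, via alkenyllithium 6 (not isolated), via alkenylmagnesium bromide 7 (not isolated)
Conditions: t-BuLi (2 equiv), Et2O, −78 °C; MgBr2·OEt2; CuI (10 mol %), 5, THF, −40 → 0 °C; then H2O
Reagents that add atoms: none
Why: iodine–lithium exchange and transmetalation proceed with retention, and the CuI-catalysed Grignard opening of the epoxide at its CH2 terminus (C1–C10 bond) leaves the C–O bond of the stereocentre untouched, so C2 keeps the configuration of 5.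

**Step 4**
Reactants: 8 chlorohydrin
Product: 9 (2S)-2-[(2E)-5-(4-methoxybenzyloxy)-2-methylpent-2-en-1-yl]oxirane
Conditions: K2CO3, MeOH, 23 °C
Reagents that add atoms: none
Why: intramolecular Williamson closure of the chlorohydrin (3-exo-tet) moves the epoxide to C2–C3 without touching the C2 stereocentre.

**Step 5**
Reactants: 9 epoxide; 10 isobutyronitrile
Product: 13 (4S,6E)-4-(tert-butyldimethylsilyloxy)-9-(4-methoxybenzyloxy)-2,2,6-trimethylnon-6-enenitrile, via lithiated isobutyronitrile 11 (not isolated), via lithium alkoxide 12 (not isolated)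
Conditions: LiN(i-Pr)2, 10, THF, −78 °C; 9, −78 → 0 °C; then TBSOTf, −78 → 0 °C
Reagents that add atoms: tert-butyldimethylsilyl trifluoromethanesulfonate, CC(C)(C)[Si](C)(C)OS(=O)(=O)C(F)(F)F
Why: SN2 opening of the terminal epoxide at C3 by the tertiary nitrile-stabilised carbanion installs C4 with both methyl groups and C5, and silylation of the lithium alkoxide in the same flask forestalls its addition to the nitrile and provides the C2 control element.

**Step 6**
Reactants: 13 silyloxy nitrile
Product: 15 (4S,6E)-4-(tert-butyldimethylsilyloxy)-9-(4-methoxybenzyloxy)-2,2,6-trimethylnon-6-enal, via N-aluminio aldimine 14 (not isolated)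
Conditions: i-Bu2AlH, PhMe, −78 °C; then aq. potassium sodium tartrate, 23 °C
Reagents that add atoms: water, O
Why: hydride addition to the hindered nitrile stops at the aluminium imine, whose hydrolysis gives the non-enolisable C5 aldehyde.

**Step 7**
Reactants: 15 aldehyde
Product: 16 2-[(1E,5S,7E)-5-(tert-butyldimethylsilyloxy)-10-(4-methoxybenzyloxy)-3,3,7-trimethyldeca-1,7-dien-1-yl]-4,4,5,5-tetramethyl-1,3,2-dioxaborolane
Conditions: Cl2CHBpin, CrCl2, LiI, THF, 23 °C
Reagents that add atoms: 2-(dichloromethyl)-4,4,5,5-tetramethyl-1,3,2-dioxaborolane, ClC(Cl)B1OC(C)(C)C(C)(C)O1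
Why: Takai–Utimoto boryl olefination, in which a geminal dichromium reagent adds to the aldehyde and eliminates to the (E)-alkenylboronate (C5=C6), a reaction type that tolerates α-quaternary aldehydes.

**Step 8**
Reactants: 16 (E)-alkenylboronate; 17 methyl (Z)-3-iodoacrylate
Product: 18 methyl (2Z,4E,8S,10E)-8-(tert-butyldimethylsilyloxy)-13-(4-methoxybenzyloxy)-6,6,10-trimethyltrideca-2,4,10-trienoate
Conditions: PdCl2(dppf) (5 mol %), K3PO4, THF/H2O, 23 °C, dark
Reagents that add atoms: none
Why: Suzuki–Miyaura coupling with retention at both sp2 carbons forms C6–C7 and should deliver the (2Z,4E)-dienoate at room temperature, one step before it is used.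

**Step 9**
Reactants: 18 (2Z,4E,10E)-trienoate
Product: 19 methyl (1R,2S,4aR,7R,8aS)-7-(tert-butyldimethylsilyloxy)-1-[2-(4-methoxybenzyloxy)ethyl]-5,5,8a-trimethyl-1,2,4a,5,6,7,8,8a-octahydronaphthalene-2-carboxylate
Conditions: 1,2-dichlorobenzene (0.01 M), BHT (10 mol %), base-washed sealed tube, 180–200 °C
Reagents that add atoms: none
Why: Thermal intramolecular Diels–Alder reaction, a concerted suprafacial [4+2] cycloaddition in which the C5=C6–C7=C8 dienoate adds across the C9=C10 alkene, forming C5–C10 and C8–C9 and leaving C6=C7; the closest known reaction type is the thermal cyclisation of unactivated 1,3,9-decatrienes to octalins, here assisted by the reactive-rotamer effect of the C4 gem-dimethyl group. Ring B (six-membered) closes by the [4+2] union itself, and ring A (six-membered) closes through the same C5–C10 bond in the exo sense with respect to both π systems, its C1–C4 tether adopting a chair. At C9 and C10 the E geometry of the dienophile is transferred, so C20 and C11 end cis; at C8 the Z geometry places the ester inside the diene, so it ends cis to H9 and trans to C11; at the C5/C10 fusion the tether-exo chair transition state (C20 and C11 endo) gives the trans-decalin. Absolute configuration follows from C2: of the two trans-fusing chairs only the one with the silyloxy group equatorial is accessible, because the axial alternative is syn-axial to both the C4 and the C10 methyl groups, and with (S)-C2 this should give 5R,8S,9R,10S (the facial isomer is a diastereomer and is removed here, before C2 is erased). The step needs trans- over cis-fusion and an intact Z-enoate: the first is favoured by the chair tether and by the inside ester, which in the cis-fusing transition state would be pressed against C11, and the second by the absence of any hydrogen that could undergo a 1,5-shift (C4 is quaternary, the other diene terminus carries the ester) and by acid-free, radical-inhibited conditions.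

**Step 10**
Reactants: 19 cycloadduct
Product: 20 methyl (1R,2S,4aR,7R,8aS)-7-hydroxy-1-[2-(4-methoxybenzyloxy)ethyl]-5,5,8a-trimethyl-1,2,4a,5,6,7,8,8a-octahydronaphthalene-2-carboxylate
Conditions: HF·pyridine, pyridine, THF, 0 → 23 °C
Reagents that add atoms: none
Why: fluoride cleavage of the silyl ether under non-basic conditions should leave the epimerisable, allylic C8 ester and the PMB ether untouched.

**Step 11**
Reactants: 20 secondary alcohol
Product: 21 methyl (1R,2S,4aR,7R,8aS)-1-[2-(4-methoxybenzyloxy)ethyl]-5,5,8a-trimethyl-7-[(phenoxycarbonothioyl)oxy]-1,2,4a,5,6,7,8,8a-octahydronaphthalene-2-carboxylate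
Conditions: PhOC(S)Cl, pyridine, DMAP (cat.), CH2Cl2, 23 °C
Reagents that add atoms: O-phenyl chlorothionoformate, S=C(Cl)Oc1ccccc1
Why: acylation of the unhindered equatorial alcohol gives the thionocarbonate needed for radical deoxygenation.

**Step 12**
Reactants: 21 thionocarbonate
Product: 22 methyl (1R,2S,4aR,8aS)-1-[2-(4-methoxybenzyloxy)ethyl]-5,5,8a-trimethyl-1,2,4a,5,6,7,8,8a-octahydronaphthalene-2-carboxylate
Conditions: Bu3SnH, AIBN (cat.), PhMe, 100 °C
Reagents that add atoms: none
Why: Barton–McCombie deoxygenation (stannyl radical addition to C=S, β-scission to the secondary C2 radical, hydrogen transfer) removes the control element; the C2 radical cannot reach C6=C7 in the rigid trans-decalin, and esters and the PMB ether are inert.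

**Step 13**
Reactants: 22 PMB ether
Product: 23 methyl (1R,2S,4aR,8aS)-1-(2-hydroxyethyl)-5,5,8a-trimethyl-1,2,4a,5,6,7,8,8a-octahydronaphthalene-2-carboxylate
Conditions: DDQ, CH2Cl2/pH 7 buffer, 0 °C; crude used at once
Reagents that add atoms: none
Why: oxidative PMB cleavage (benzylic hydride abstraction, hydrolysis of the oxocarbenium ion) is neutral, and the cold buffered medium with immediate use of the alcohol is meant to forestall δ-lactonisation onto the C17 ester.

**Step 14**
Reactants: 23 primary alcohol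
Product: 24 methyl (1R,2S,4aR,8aS)-1-(2-iodoethyl)-5,5,8a-trimethyl-1,2,4a,5,6,7,8,8a-octahydronaphthalene-2-carboxylate
Conditions: I2, PPh3, imidazole, CH2Cl2, 0 °C
Reagents that add atoms: iodine, II
Why: Appel-type iodination by SN2 displacement of the alkoxyphosphonium ion at the primary C12.

**Step 15**
Reactants: 25 methyl 4-hydroxybut-2-ynoate
Product: 26 methyl 4-acetoxybut-2-ynoate
Conditions: Ac2O, pyridine, DMAP (cat.), CH2Cl2, 0 °C
Reagents that add atoms: acetic anhydride, CC(=O)OC(C)=O
Why: routine O-acetylation installs the C16 acetate before the alkene is formed.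

**Step 16**
Reactants: 26 acetoxy ynoate
Product: 27 methyl (2Z)-4-acetoxy-3-iodobut-2-enoate
Conditions: NaI, AcOH, 70 °C
Reagents that add atoms: sodium iodide, [Na+].[I-]
Why: conjugate hydroiodination of the ynoate in acetic acid proceeds by anti addition, so iodine ends cis to the ester, which fixes the C13=C14 geometry.

**Step 17**
Reactants: 24 primary iodide; 27 (Z)-β-iodoenoate
Product: 29 methyl (1R,2S,4aR,8aS)-1-[(3E)-3-(acetoxymethyl)-5-methoxy-5-oxopent-3-en-1-yl]-5,5,8a-trimethyl-1,2,4a,5,6,7,8,8a-octahydronaphthalene-2-carboxylate (CNP0190145.1), via alkylzinc iodide 28 (not isolated)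
Conditions: Zn dust (activated with BrCH2CH2Br/Me3SiCl), LiCl, THF, 40 °C; then 27 (1.2 equiv), PdCl2(dppf) (5 mol %), THF, 23 °C
Reagents that add atoms: none
Why: zinc insertion into the primary iodide tolerates both esters, and Negishi sp3–sp2 coupling with retention places C12 cis to the C15 ester; oxidative addition of zerovalent palladium to the vinyl iodide should outpace ionisation of the allylic acetate.

**Compound list**
1 | pent-3-yn-1-ol | CC#CCCO | starting material
2 | 1-methoxy-4-[(pent-3-yn-1-yloxy)methyl]benzene | CC#CCCOCc1ccc(OC)cc1 | intermediate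
3 | chlorobis(cyclopentadienyl)[(E)-5-(4-methoxybenzyloxy)pent-2-en-2-yl]zirconium (not isolated) | Cl[Zr](C1C=CC=C1)(C1C=CC=C1)/C(C)=C/CCOCc1ccc(OC)cc1 | intermediate
4 | 1-({[(3E)-4-iodopent-3-en-1-yl]oxy}methyl)-4-methoxybenzene | I/C(C)=C/CCOCc1ccc(OC)cc1 | intermediate
5 | (S)-epichlorohydrin, (2S)-2-(chloromethyl)oxirane | ClC[C@@H]1CO1 | starting material
6 | [(Z)-5-(4-methoxybenzyloxy)pent-2-en-2-yl]lithium (not isolated) | [Li]/C(C)=C/CCOCc1ccc(OC)cc1 | intermediate
7 | [(E)-5-(4-methoxybenzyloxy)pent-2-en-2-yl]magnesium bromide (not isolated) | Br[Mg]/C(C)=C/CCOCc1ccc(OC)cc1 | intermediate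
8 | (2S,4E)-1-chloro-7-(4-methoxybenzyloxy)-4-methylhept-4-en-2-ol | ClC[C@@H](O)C/C(C)=C/CCOCc1ccc(OC)cc1 | intermediate
9 | (2S)-2-[(2E)-5-(4-methoxybenzyloxy)-2-methylpent-2-en-1-yl]oxirane | C1O[C@H]1C/C(C)=C/CCOCc1ccc(OC)cc1 | intermediate
10 | isobutyronitrile (2-methylpropanenitrile) | CC(C)C#N | starting material
11 | 2-lithio-2-methylpropanenitrile (not isolated) | [Li]C(C)(C)C#N | intermediate
12 | lithium (4S,6E)-1-cyano-... alkoxide: lithium salt of (4S,6E)-4-hydroxy-9-(4-methoxybenzyloxy)-2,2,6-trimethylnon-6-enenitrile (not isolated) | N#CC(C)(C)C[C@@H](O[Li])C/C(C)=C/CCOCc1ccc(OC)cc1 | intermediate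
13 | (4S,6E)-4-(tert-butyldimethylsilyloxy)-9-(4-methoxybenzyloxy)-2,2,6-trimethylnon-6-enenitrile | N#CC(C)(C)C[C@@H](O[Si](C)(C)C(C)(C)C)C/C(C)=C/CCOCc1ccc(OC)cc1 | intermediate
14 | N-(diisobutylaluminio) aldimine of aldehyde 15 (not isolated) | CC(C)C[Al](CC(C)C)N=CC(C)(C)C[C@@H](O[Si](C)(C)C(C)(C)C)C/C(C)=C/CCOCc1ccc(OC)cc1 | intermediate
15 | (4S,6E)-4-(tert-butyldimethylsilyloxy)-9-(4-methoxybenzyloxy)-2,2,6-trimethylnon-6-enal | O=CC(C)(C)C[C@@H](O[Si](C)(C)C(C)(C)C)C/C(C)=C/CCOCc1ccc(OC)cc1 | intermediate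
16 | 2-[(1E,5S,7E)-5-(tert-butyldimethylsilyloxy)-10-(4-methoxybenzyloxy)-3,3,7-trimethyldeca-1,7-dien-1-yl]-4,4,5,5-tetramethyl-1,3,2-dioxaborolane | CC1(C)OB(/C=C/C(C)(C)C[C@@H](O[Si](C)(C)C(C)(C)C)C/C(C)=C/CCOCc2ccc(OC)cc2)OC1(C)C | intermediate
17 | methyl (Z)-3-iodoacrylate | COC(=O)/C=C\I | starting material
18 | methyl (2Z,4E,8S,10E)-8-(tert-butyldimethylsilyloxy)-13-(4-methoxybenzyloxy)-6,6,10-trimethyltrideca-2,4,10-trienoate | COC(=O)/C=C\C=C\C(C)(C)C[C@@H](O[Si](C)(C)C(C)(C)C)C/C(C)=C/CCOCc1ccc(OC)cc1 | intermediate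
19 | methyl (1R,2S,4aR,7R,8aS)-7-(tert-butyldimethylsilyloxy)-1-[2-(4-methoxybenzyloxy)ethyl]-5,5,8a-trimethyl-1,2,4a,5,6,7,8,8a-octahydronaphthalene-2-carboxylate | COc1ccc(COCC[C@@H]2[C@@H](C(=O)OC)C=C[C@@H]3C(C)(C)C[C@@H](O[Si](C)(C)C(C)(C)C)C[C@@]23C)cc1 | intermediate
20 | methyl (1R,2S,4aR,7R,8aS)-7-hydroxy-1-[2-(4-methoxybenzyloxy)ethyl]-5,5,8a-trimethyl-1,2,4a,5,6,7,8,8a-octahydronaphthalene-2-carboxylate | COc1ccc(COCC[C@@H]2[C@@H](C(=O)OC)C=C[C@@H]3C(C)(C)C[C@@H](O)C[C@@]23C)cc1 | intermediate
21 | O-phenyl thionocarbonate of 20 at C2 (naphthalene position 7) | COc1ccc(COCC[C@@H]2[C@@H](C(=O)OC)C=C[C@@H]3C(C)(C)C[C@@H](OC(=S)Oc4ccccc4)C[C@@]23C)cc1 | intermediate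
22 | methyl (1R,2S,4aR,8aS)-1-[2-(4-methoxybenzyloxy)ethyl]-5,5,8a-trimethyl-1,2,4a,5,6,7,8,8a-octahydronaphthalene-2-carboxylate | COc1ccc(COCC[C@@H]2[C@@H](C(=O)OC)C=C[C@@H]3C(C)(C)CCC[C@@]23C)cc1 | intermediate
23 | methyl (1R,2S,4aR,8aS)-1-(2-hydroxyethyl)-5,5,8a-trimethyl-1,2,4a,5,6,7,8,8a-octahydronaphthalene-2-carboxylate | OCC[C@@H]1[C@@H](C(=O)OC)C=C[C@@H]2C(C)(C)CCC[C@@]12C | intermediate
24 | methyl (1R,2S,4aR,8aS)-1-(2-iodoethyl)-5,5,8a-trimethyl-1,2,4a,5,6,7,8,8a-octahydronaphthalene-2-carboxylate | ICC[C@@H]1[C@@H](C(=O)OC)C=C[C@@H]2C(C)(C)CCC[C@@]12C | intermediate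
25 | methyl 4-hydroxybut-2-ynoate | COC(=O)C#CCO | starting material
26 | methyl 4-acetoxybut-2-ynoate | COC(=O)C#CCOC(C)=O | intermediate
27 | methyl (2Z)-4-acetoxy-3-iodobut-2-enoate | COC(=O)/C=C(\I)COC(C)=O | intermediate
28 | alkylzinc iodide from 24 (iodozincio in place of iodine at C12; not isolated) | I[Zn]CC[C@@H]1[C@@H](C(=O)OC)C=C[C@@H]2C(C)(C)CCC[C@@]12C | intermediate
29 | methyl (1R,2S,4aR,8aS)-1-[(3E)-3-(acetoxymethyl)-5-methoxy-5-oxopent-3-en-1-yl]-5,5,8a-trimethyl-1,2,4a,5,6,7,8,8a-octahydronaphthalene-2-carboxylate (CNP0190145.1) | COC(=O)/C=C(\CC[C@@H]1[C@@H](C(=O)OC)C=C[C@@H]2C(C)(C)CCC[C@@]12C)COC(C)=O | target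

**Totals**
Total step count: 17. Longest linear sequence: 15 (steps 1–14 and 17).

**Steps most likely to fail**

1. Step 9.
   - Risk: too small a preference for the tether-exo (trans-fusing) over the tether-endo (cis-fusing) transition state, or thermal Z→E drift of the enoate before cycloaddition, which would deliver the C8 epimer.

2. Step 17.
   - Risk: ionisation of the allylic acetate (in 27 or in the product) by zerovalent palladium followed by allylic substitution by the zinc reagent, or slow transmetalation with β-hydride elimination.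
   - Fallback: the C16 oxygen is carried through the coupling as a silyl ether and acetylated last.
   - Course: it sets out from ynoate 25 and iodide 24. NaI/AcOH on 25 gives methyl (2Z)-4-hydroxy-3-iodobut-2-enoate F1. TBSCl/imidazole gives its silyl ether F2. Negishi coupling with zinc reagent 28 (from 24) gives the coupled silyl ether F3. HF·pyridine gives the allylic alcohol F4 (hydroxymethyl and ester are trans, so no butenolide can form). Ac2O/pyridine gives 29.

3. Step 8.
   - Risk: loss of the Z geometry of the acrylate unit under basic palladium conditions, or protodeboronation of 16.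
   - Fallback: the dienoate is built by two olefinations under kinetic control.
   - Course: it sets out from aldehyde 15. Horner–Wadsworth–Emmons reaction with diethyl (N-methoxy-N-methylcarbamoylmethyl)phosphonate (NaH, THF) gives the (E)-enamide F5. i-Bu2AlH (−78 °C) gives the (E)-enal F6. Still–Gennari olefination (methyl bis(2,2,2-trifluoroethyl)phosphonoacetate, KN(SiMe3)2, 18-crown-6, THF, −78 °C) gives the (2Z,4E)-dienoate 18.

**Further compounds**
F1 | step 17 | methyl (2Z)-4-hydroxy-3-iodobut-2-enoate | COC(=O)/C=C(\I)CO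
F2 | step 17 | methyl (2Z)-4-(tert-butyldimethylsilyloxy)-3-iodobut-2-enoate | COC(=O)/C=C(\I)CO[Si](C)(C)C(C)(C)C
F3 | step 17 | C16 silyl ether analogue of 29 (OTBS in place of OAc) | COC(=O)/C=C(\CC[C@@H]1[C@@H](C(=O)OC)C=C[C@@H]2C(C)(C)CCC[C@@]12C)CO[Si](C)(C)C(C)(C)C
F4 | step 17 | C16 alcohol analogue of 29 (OH in place of OAc) | COC(=O)/C=C(\CC[C@@H]1[C@@H](C(=O)OC)C=C[C@@H]2C(C)(C)CCC[C@@]12C)CO
F5 | step 8 | (2E,6S,8E)-6-(tert-butyldimethylsilyloxy)-N-methoxy-11-(4-methoxybenzyloxy)-N,4,4,8-tetramethylundeca-2,8-dienamide | CON(C)C(=O)/C=C/C(C)(C)C[C@@H](O[Si](C)(C)C(C)(C)C)C/C(C)=C/CCOCc1ccc(OC)cc1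
F6 | step 8 | (2E,6S,8E)-6-(tert-butyldimethylsilyloxy)-11-(4-methoxybenzyloxy)-4,4,8-trimethylundeca-2,8-dienal | O=C/C=C/C(C)(C)C[C@@H](O[Si](C)(C)C(C)(C)C)C/C(C)=C/CCOCc1ccc(OC)cc1
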